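Ring C is cut at its only unsubstituted carbon. C3 carries a single hydrogen and sits between the C4 carbonyl and the oxygen-bearing C2, so both of its ring bonds can be made from one phosphorus ylide carbon and two carboxyl-derived carbons. In a single operation the ylide is C-acylated by a silyl ester (C3–C4) and the acylphosphorane so formed olefinates the adjacent aryl ester carbonyl (C2=C3), which closes the pyranone with O1–C2 already in place. The precursor is the tert-butyldimethylsilyl ester of 2-hydroxy-3,4,5-trimethoxybenzoic acid (ring A) whose phenol oxygen carries the 3-benzyloxy-4,5-dimethoxybenzoyl group (ring B); hydrogenolysis then frees the 3'-hydroxyl.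

Key step: step 6

Remark: the target is read as achiral 2-(3-hydroxy-4,5-dimethoxyphenyl)-6,7,8-trimethoxy-4H-chromen-4-one. The acyl donor is carried as a tert-butyldimethylsilyl ester because a trimethylsilyl ester would not survive handling, and the ylide is used as its C-trimethylsilyl derivative, made in the flask from methylenetriphenylphosphorane, so that the acyl ylide arises by loss of silicon and no second equivalent of basic ylide is needed.

Step 1
Reactants: 1 3,4,5-trimethoxybenzoic acid
Product: 2 2-bromo-3,4,5-trimethoxybenzoic acid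
Conditions: Br2 (1.05 equiv), CHCl3, trace H2O, reflux
Reagents that add atoms: bromine, BrBr
Why: Electrophilic aromatic bromination, in which C2 and C6 are the only open positions, are equivalent and are activated by ortho and para methoxy groups, while the first bromine and the carboxyl group discourage a second substitution.

Step 2
Reactants: 2 2-bromo-3,4,5-trimethoxybenzoic acid
Product: 3 2-hydroxy-3,4,5-trimethoxybenzoic acid
Conditions: NaOH (5 equiv), CuSO4·5H2O (0.1 equiv, divalent copper), pyridine (0.5 equiv), H2O, reflux; then HCl to pH 1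
Reagents that add atoms: sodium hydroxide, [Na+].[OH-]
Why: Copper-catalysed Ullmann-type hydroxylation of an ortho-bromobenzoate, in which the neighbouring carboxylate binds copper and speeds displacement of bromide by hydroxide, while the aryl methyl ethers are inert to aqueous base.

Step 3
Reactants: 4 3-hydroxy-4,5-dimethoxybenzoic acid
Product: 6 3-(benzyloxy)-4,5-dimethoxybenzoic acid, via benzyl 3-(benzyloxy)-4,5-dimethoxybenzoate 5 (not isolated)
Conditions: BnBr (2.2 equiv), K2CO3, DMF, 60 °C; then MeOH, 4 M NaOH added to the same flask, 60 °C; HCl to pH 2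
Reagents that add atoms: benzyl bromide, BrCc1ccccc1
Why: Williamson O-alkylation of phenoxide and carboxylate followed by saponification of the benzyl ester only, since the aryl benzyl ether is inert to hydroxide.

Step 4
Reactants: 6 3-(benzyloxy)-4,5-dimethoxybenzoic acid; 3 2-hydroxy-3,4,5-trimethoxybenzoic acid
Product: 8 2-{[3-(benzyloxy)-4,5-dimethoxybenzoyl]oxy}-3,4,5-trimethoxybenzoic acid, via 3-(benzyloxy)-4,5-dimethoxybenzoyl chloride 7 (not isolated)
Conditions: 6, (COCl)2, DMF (cat.), CH2Cl2, 0 °C to rt, evaporate; then 3, pyridine, DMAP (cat.), CH2Cl2, 0 °C to rt; cold 1 M HCl work-up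
Reagents that add atoms: none
Why: DMF-catalysed acid chloride formation followed by Einhorn-type O-acylation of the phenol of 3 in pyridine, where any mixed anhydride formed at the carboxyl group either passes the aroyl group to the adjacent phenol oxygen or is hydrolysed on work-up.

Step 5
Reactants: 8 2-{[3-(benzyloxy)-4,5-dimethoxybenzoyl]oxy}-3,4,5-trimethoxybenzoic acid
Product: 9 tert-butyldimethylsilyl 2-{[3-(benzyloxy)-4,5-dimethoxybenzoyl]oxy}-3,4,5-trimethoxybenzoate
Conditions: MTBSTFA (1.2 equiv), dry MeCN, rt to 50 °C; volatiles removed under high vacuum with toluene co-evaporation; used at once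
Reagents that add atoms: N-(tert-butyldimethylsilyl)-N-methyltrifluoroacetamide (MTBSTFA), CN([Si](C)(C)C(C)(C)C)C(=O)C(F)(F)F
Why: Neutral silyl transfer from the N-silyl amide to the carboxylic acid should give the silyl ester without nucleophilic base or aqueous work-up, so the aryl ester is untouched and the moisture-sensitive product is obtained by evaporation alone.

Step 6
Reactants: 9 tert-butyldimethylsilyl 2-{[3-(benzyloxy)-4,5-dimethoxybenzoyl]oxy}-3,4,5-trimethoxybenzoate; 10 methyltriphenylphosphonium bromide
Product: 14 2-[3-(benzyloxy)-4,5-dimethoxyphenyl]-6,7,8-trimethoxy-4H-chromen-4-one, via methylenetriphenylphosphorane 11 (not isolated), via (trimethylsilyl)methylenetriphenylphosphorane 12 (not isolated), via acyl ylide 13 (not isolated)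
Conditions: 10 (2.4 equiv), NaN(SiMe3)2 (2.3 equiv), THF, 0 °C to rt; Me3SiCl (1.15 equiv), 0 °C to rt; then 9 (1.0 equiv) in THF, 0 °C to rt; then reflux (toluene after solvent exchange if closure is slow)
Reagents that add atoms: none
Why: NaN(SiMe3)2 converts 10 into 11, half of which is C-silylated by Me3SiCl and deprotonated by the other half to give 12 beside inert methyltriphenylphosphonium chloride; the ylide carbon of 12 then adds to the silyl ester carbonyl of 9, tert-butyldimethylsiloxide is expelled and at once strips the Me3Si group from the α-silyl acylphosphonium ion, giving the stabilised acyl ylide 13 (C3–C4 formed) and a neutral disiloxane. On heating, the ylide carbon of 13 adds to the neighbouring aryl ester carbonyl and the oxaphosphetane collapses to the C2=C3 double bond and Ph3PO. The closest known reaction types are the C-acylation of silylated phosphorus ylides by silyl esters and the intramolecular Wittig olefination of an ester carbonyl by an ortho-acyloxyphenacylidenephosphorane, an established entry to 4H-chromen-4-ones. Ring C closes in a 6-exo-trig mode by C2–C3 bond formation at carbon, the O1–C2 bond being present from the start as the ester C–O bond. No stereocentre arises, and the new double bond can only be endocyclic. The step needs the first acylation to occur at the silyl ester and not at the aryl ester: siloxide departs easily and is consumed irreversibly at silicon, the aryl ester carbonyl is deactivated by the three alkoxy donors of ring B, and the bulky, weakly basic silyl ylide, used without excess, should discriminate better than the parent methylene ylide.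

Step 7
Reactants: 14 2-[3-(benzyloxy)-4,5-dimethoxyphenyl]-6,7,8-trimethoxy-4H-chromen-4-one
Product: 15 2-(3-hydroxy-4,5-dimethoxyphenyl)-6,7,8-trimethoxy-4H-chromen-4-one
Conditions: H2 (1 atm), 10% Pd/C, EtOAc/MeOH, rt; stopped when 14 is consumed
Reagents that add atoms: none
Why: Palladium-catalysed hydrogenolysis of the aryl benzyl ether, under which the aryl methyl ethers and the conjugated C2=C3 bond of the chromen-4-one should survive at 1 atm and room temperature.

Compound list
1 | 3,4,5-trimethoxybenzoic acid | COc1cc(C(=O)O)cc(OC)c1OC | starting material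
2 | 2-bromo-3,4,5-trimethoxybenzoic acid | COc1cc(C(=O)O)c(Br)c(OC)c1OC | intermediate
3 | 2-hydroxy-3,4,5-trimethoxybenzoic acid | COc1cc(C(=O)O)c(O)c(OC)c1OC | intermediate
4 | 3-hydroxy-4,5-dimethoxybenzoic acid | COc1cc(C(=O)O)cc(O)c1OC | starting material
5 | benzyl 3-(benzyloxy)-4,5-dimethoxybenzoate | COc1cc(C(=O)OCc2ccccc2)cc(OCc2ccccc2)c1OC | intermediate
6 | 3-(benzyloxy)-4,5-dimethoxybenzoic acid | COc1cc(C(=O)O)cc(OCc2ccccc2)c1OC | intermediate
7 | 3-(benzyloxy)-4,5-dimethoxybenzoyl chloride | COc1cc(C(Cl)=O)cc(OCc2ccccc2)c1OC | intermediate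
8 | 2-{[3-(benzyloxy)-4,5-dimethoxybenzoyl]oxy}-3,4,5-trimethoxybenzoic acid | COc1cc(C(=O)O)c(OC(=O)c2cc(OC)c(OC)c(OCc3ccccc3)c2)c(OC)c1OC | intermediate
9 | tert-butyldimethylsilyl 2-{[3-(benzyloxy)-4,5-dimethoxybenzoyl]oxy}-3,4,5-trimethoxybenzoate | COc1cc(C(=O)O[Si](C)(C)C(C)(C)C)c(OC(=O)c2cc(OC)c(OC)c(OCc3ccccc3)c2)c(OC)c1OC | intermediate
10 | methyltriphenylphosphonium bromide | C[P+](c1ccccc1)(c1ccccc1)c1ccccc1.[Br-] | starting material
11 | methylenetriphenylphosphorane | C=P(c1ccccc1)(c1ccccc1)c1ccccc1 | intermediate
12 | (trimethylsilyl)methylenetriphenylphosphorane | C[Si](C)(C)C=P(c1ccccc1)(c1ccccc1)c1ccccc1 | intermediate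
13 | (2-{2-[(3-benzyloxy-4,5-dimethoxybenzoyl)oxy]-3,4,5-trimethoxyphenyl}-2-oxoethylidene)triphenylphosphorane (acyl ylide) | COc1cc(C(=O)C=P(c2ccccc2)(c2ccccc2)c2ccccc2)c(OC(=O)c2cc(OC)c(OC)c(OCc3ccccc3)c2)c(OC)c1OC | intermediate
14 | 2-[3-(benzyloxy)-4,5-dimethoxyphenyl]-6,7,8-trimethoxy-4H-chromen-4-one | COc1cc(-c2cc(=O)c3cc(OC)c(OC)c(OC)c3o2)cc(OCc4ccccc4)c1OC | intermediate
15 | 2-(3-hydroxy-4,5-dimethoxyphenyl)-6,7,8-trimethoxy-4H-chromen-4-one | COc1cc(-c2cc(=O)c3cc(OC)c(OC)c(OC)c3o2)cc(O)c1OC | target

Total step count: 7. Longest linear sequence: 6 steps (steps 1, 2, 4, 5, 6 and 7, from 1 to 15).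

Steps most likely to fail

Step 6. The ylide may attack the aryl ester carbonyl instead of the silyl ester, moving the ring B aroyl group onto phosphorus and releasing the ring A phenoxide. The silyl ester may also hydrolyse before it meets the ylide, or the stabilised ylide may close only sluggishly onto the electron-rich aryl ester. The fallback closes ring C at O1–C2 by known chemistry and sets out from 3. Excess MeLi in THF (0 °C to rt, acidic work-up) should turn the carboxyl group into the methyl ketone 1-(2-hydroxy-3,4,5-trimethoxyphenyl)ethan-1-one F1. O-Aroylation with 7 (made as in step 4) in pyridine should give 2-acetyl-4,5,6-trimethoxyphenyl 3-(benzyloxy)-4,5-dimethoxybenzoate F2. Baker–Venkataraman rearrangement (KOH, pyridine, 50 °C) should give 1-[3-(benzyloxy)-4,5-dimethoxyphenyl]-3-(2-hydroxy-3,4,5-trimethoxyphenyl)propane-1,3-dione F3. Cyclodehydration (catalytic H2SO4, AcOH, 90 °C) should then return to the route at 14.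

Step 4. Acylation may occur at the carboxylate instead of the hindered, hydrogen-bonded phenol, leading to mixed anhydrides and transfer of the salicyloyl unit between molecules. The fallback masks the carboxyl group and sets out from 3. Allyl bromide with KHCO3 in DMF should esterify the acid only, giving allyl 2-hydroxy-3,4,5-trimethoxybenzoate F4. Aroylation with 7 (Et3N, DMAP, CH2Cl2) should give allyl 2-{[3-(benzyloxy)-4,5-dimethoxybenzoyl]oxy}-3,4,5-trimethoxybenzoate F5. Deallylation with Pd(PPh3)4 (zerovalent palladium) and N-methylaniline in THF at rt, which leaves the benzyl ether and the aryl ester alone, should return to the route at 8.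

Step 2. Substitution at the doubly ortho-flanked carbon may stall, or reductive loss of bromine may return the unhydroxylated acid. The fallback replaces copper-mediated substitution by metalation, borylation and oxidation and sets out from 2. n-BuLi (2.1 equiv, THF, −78 °C) should deprotonate the acid and exchange bromine for lithium. B(OMe)3 followed by aqueous work-up should give 2-borono-3,4,5-trimethoxybenzoic acid F6. Oxidation with H2O2 and NaOH at 0 °C should return to the route at 3.

Further compounds
F1 | step 6 | 1-(2-hydroxy-3,4,5-trimethoxyphenyl)ethan-1-one | COc1cc(C(C)=O)c(O)c(OC)c1OC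
F2 | step 6 | 2-acetyl-4,5,6-trimethoxyphenyl 3-(benzyloxy)-4,5-dimethoxybenzoate | COc1cc(C(C)=O)c(OC(=O)c2cc(OC)c(OC)c(OCc3ccccc3)c2)c(OC)c1OC
F3 | step 6 | 1-[3-(benzyloxy)-4,5-dimethoxyphenyl]-3-(2-hydroxy-3,4,5-trimethoxyphenyl)propane-1,3-dione | COc1cc(C(=O)CC(=O)c2cc(OC)c(OC)c(OCc3ccccc3)c2)c(O)c(OC)c1OC
F4 | step 4 | allyl 2-hydroxy-3,4,5-trimethoxybenzoate | C=CCOC(=O)c1cc(OC)c(OC)c(OC)c1O
F5 | step 4 | allyl 2-{[3-(benzyloxy)-4,5-dimethoxybenzoyl]oxy}-3,4,5-trimethoxybenzoate | C=CCOC(=O)c1cc(OC)c(OC)c(OC)c1OC(=O)c1cc(OC)c(OC)c(OCc2ccccc2)c1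
F6 | step 2 | 2-borono-3,4,5-trimethoxybenzoic acid | COc1cc(C(=O)O)c(B(O)O)c(OC)c1OC
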